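**Retrosynthetic overview**

1. The C40 polyene is cut at the two C11=C12 bonds (carotenoid numbering within each half) into the ε-type C15 phosphonium salt 8, the C10 dialdehyde 9 and the β-type C15 phosphonium salt 16, joined by two Wittig reactions.
2. Both salts come from one C13 ketone, (3S,6R)-3-hydroxy-α-ionone 5. Mitsunobu inversion at C3 gives ring ε. Syn-epoxidation of C4=C5 followed by vinylogous E1cB opening from C6–H moves the alkene to C5=C6 and leaves the cis-3,4-diol of ring β.
3. Ketone 5 comes from the bridged lactone 3 (reduction, Wittig), and 3 from 4-methyl-2H-pyran-2-one 1 and isobutylene 2 by an enantioselective inverse-demand [4+2] cycloaddition that forms C1–C6 and C2–C3.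
4. Enabling feature: in the ring C1–C6, C3 (bearing O) and C6 (bearing C7) stand 1,4 across the C4=C5(Me) bond, and C1(Me)2–C2H2 is an intact isobutylene unit. The ring is therefore the adduct of isobutylene with a diene C3=C4–C5(Me)=C6 whose terminal O and C7 are tied together as the lactone O–C(=O) of a 2-pyranone.
5. Ring order: the six-membered carbocycle is made once (step 1) and serves as ring ε and, after double-bond migration, as ring β. The lactone bridge is a temporary ring opened in steps 2–3.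

Key step: step 1

Remark: 1 and 9 are taken as purchasable; C9 of the tertiary carbinols 6, 7, 14 and 15 is an inconsequential epimer mixture; the antipode of the catalyst in step 1 that leads to (1S,4R)-3 is fixed by experiment.

**Route**

Step 1
Reactants: 1 4-methyl-2H-pyran-2-one; 2 2-methylpropene (isobutylene)
Product: 3 (1S,4R)-5,8,8-trimethyl-2-oxabicyclo[2.2.2]oct-5-en-3-one
Conditions: chiral N-triflyl imidodiphosphorimidate (IDPi) acid (2 mol%), methallyltrimethylsilane (5 mol%, converts the acid into its N-silyl form), 2 (4 equiv, condensed), CH2Cl2, −60 °C; Et3N quench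
Reagents that add atoms: none
Why: Proposed new method: the N-silylated IDPi should transfer its silyl group to the carbonyl oxygen of 1, and the resulting 2-silyloxypyrylium ion, paired with the confined chiral anion, is an electron-poor 4π component that the CH2 terminus of isobutylene attacks at the O-bound ring carbon while the developing tertiary cation is captured by the carbon next to the carbonyl, so that C2–C3 and C1–C6 of the future ring form in one concerted but strongly asynchronous inverse-electron-demand [4+2] event, after which silyl transfer to the next molecule of 1 turns the catalyst over. The closest known reaction types are Lewis-acid-catalysed (also enantioselective) inverse-demand Diels–Alder reactions of 3-carboalkoxy-2-pyranones with vinyl ethers, thermal cycloadditions of 2-pyranones with unactivated 1-alkenes, and silylium–IDPi ion-pair catalysis of Diels–Alder reactions of α,β-unsaturated esters. One ring closes, the six-membered carbocycle, by suprafacial [4πs+2πs] addition across the 3- and 6-positions of the pyranone through a boat-like transition state, and the lactone O–C(=O) of 1 is left as the two-atom bridge of the bicyclo[2.2.2]octene. The two new stereocentres are the bridgeheads: their cis relation is enforced by the lactone bridge, and their absolute sense by the face of the flat pyrylium ion that the chiral anion leaves open. The step needs regio- and enantioselectivity only, since isobutylene carries two identical groups on each carbon and there is no endo/exo question; the regiochemistry follows from Markovnikov polarisation, with positive charge building on the dimethyl-substituted carbon and the first bond forming at the most electrophilic, O-bound terminus. The low temperature should keep the adduct from losing CO2.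

Step 2
Reactants: 3 (1S,4R)-5,8,8-trimethyl-2-oxabicyclo[2.2.2]oct-5-en-3-one
Product: 4 (1S,4R)-5,8,8-trimethyl-2-oxabicyclo[2.2.2]oct-5-en-3-ol (anomer mixture)
Conditions: iBu2AlH (1.05 equiv), CH2Cl2, −78 °C; aq. potassium sodium tartrate (KNaC4H4O6)
Reagents that add atoms: none
Why: Partial lactone-to-lactol reduction by iBu2AlH at −78 °C stops at the aluminium hemiacetal, leaving the bridgehead stereocentres untouched and the new hemiacetal carbon as an inconsequential anomer mixture.

Step 3
Reactants: 4 (1S,4R)-5,8,8-trimethyl-2-oxabicyclo[2.2.2]oct-5-en-3-ol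
Product: 5 (3E)-4-[(1R,4S)-4-hydroxy-2,6,6-trimethylcyclohex-2-en-1-yl]but-3-en-2-one, i.e. (3S,6R)-3-hydroxy-α-ionone (hydroxyl cis to the side chain)
Conditions: Ph3P=CHC(O)CH3 (1.5 equiv), toluene, 70 °C
Reagents that add atoms: 1-(triphenyl-λ5-phosphanylidene)propan-2-one, CC(=O)C=P(c1ccccc1)(c1ccccc1)c1ccccc1
Why: Wittig olefination of the lactol through its open hydroxy-aldehyde form with a stabilised, non-basic ylide should give the (E)-enone without enolising the β,γ-unsaturated aldehyde, so C6 keeps its configuration and C3 is released as the cis-alcohol.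

Step 4
Reactants: 5 (3S,6R)-3-hydroxy-α-ionone
Product: 6 (1E)-1-[(1R,4S)-4-hydroxy-2,6,6-trimethylcyclohex-2-en-1-yl]-3-methylpenta-1,4-dien-3-ol
Conditions: CH2=CHMgBr (3 equiv), THF, −78 → −20 °C; sat. aq. NH4Cl
Reagents that add atoms: vinylmagnesium bromide, C=C[Mg]Br
Why: Grignard 1,2-addition to the ionone-type methyl ketone (the first equivalent is used up by the hydroxyl, and the β-carbon is shielded by the ring) gives the vinyl carbinol, whose new centre C9 is planarised again in step 6.

Step 5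
Reactants: 6 (1E)-1-[(1R,4S)-4-hydroxy-2,6,6-trimethylcyclohex-2-en-1-yl]-3-methylpenta-1,4-dien-3-ol
Product: 7 (1R,4R)-4-[(1E)-3-hydroxy-3-methylpenta-1,4-dien-1-yl]-3,5,5-trimethylcyclohex-2-en-1-yl benzoate
Conditions: PhCO2H (1.5 equiv), PPh3 (1.5 equiv), DIAD (1.5 equiv), THF, 0 °C → rt
Reagents that add atoms: benzoic acid, OC(=O)c1ccccc1
Why: Mitsunobu esterification displaces the oxyphosphonium group by SN2 and so inverts C3 from S to R, giving the trans relation to C6 required in ring ε, while the tertiary carbinol is too hindered to be activated.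

Step 6
Reactants: 7 (1R,4R)-4-[(1E)-3-hydroxy-3-methylpenta-1,4-dien-1-yl]-3,5,5-trimethylcyclohex-2-en-1-yl benzoate
Product: 8 {(2E,4E)-5-[(1R,4R)-4-(benzoyloxy)-2,6,6-trimethylcyclohex-2-en-1-yl]-3-methylpenta-2,4-dien-1-yl}triphenylphosphonium bromide
Conditions: PPh3·HBr (1.1 equiv), CH2Cl2, 0 °C → rt
Reagents that add atoms: triphenylphosphine hydrobromide, [Br-].c1ccc(cc1)[PH+](c1ccccc1)c1ccccc1
Why: Acid ionisation of the tertiary bis-allylic carbinol gives a pentadienyl cation that PPh3 captures at the unhindered terminus C11 (the classical vinyl-ionol to C15-salt allylic transposition, thermodynamic E geometry at the new trisubstituted alkene), while the benzoate keeps the allylic C3–O bond from ionising.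

Step 7
Reactants: 8 ε-type C15 phosphonium bromide; 9 (2E,4E,6E)-2,7-dimethylocta-2,4,6-trienedial
Product: 11 (2E,4E,6E,8E,10E,12E)-13-[(1R,4R)-4-(benzoyloxy)-2,6,6-trimethylcyclohex-2-en-1-yl]-2,7,11-trimethyltrideca-2,4,6,8,10,12-hexaenal, via ε-C15 ylide 10 (not isolated)
Conditions: 9 (3 equiv), 1,2-epoxybutane/EtOH, 65 °C; excess 9 removed by chromatography
Reagents that add atoms: none
Why: Wittig reaction of the semistabilised allylic ylide, generated under neutral conditions when bromide opens the epoxide and the resulting alkoxide deprotonates the salt, should stop at mono-olefination of the excess symmetrical dialdehyde because the C25 aldehyde is the weaker electrophile, and Z-isomers at the new bond equilibrate to E on heating.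

Step 8
Reactants: 5 (3S,6R)-3-hydroxy-α-ionone
Product: 12 (3E)-4-[(1R,2R,5S,6S)-5-hydroxy-1,3,3-trimethyl-7-oxabicyclo[4.1.0]heptan-2-yl]but-3-en-2-one
Conditions: VO(acac)2 (3 mol%), t-BuOOH (1.5 equiv), CH2Cl2, 0 °C → rt
Reagents that add atoms: tert-butyl hydroperoxide, CC(C)(C)OO
Why: Hydroxyl-directed epoxidation of the allylic alcohol by the vanadium–alkyl hydroperoxide system delivers oxygen to C4=C5 from the face of the C3 hydroxyl, which sets C4 and C5 syn to it, and leaves the electron-poor enone alkene alone.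

Step 9
Reactants: 12 syn-epoxy alcohol
Product: 13 (3E)-4-[(3R,4S)-3,4-dihydroxy-2,6,6-trimethylcyclohex-1-en-1-yl]but-3-en-2-one, i.e. (3S,4R)-3,4-dihydroxy-β-ionone in ionone numbering
Conditions: NaOMe (0.3 equiv), MeOH, 0 °C → rt
Reagents that add atoms: none
Why: Vinylogous E1cB opening of the epoxide (deprotonation at C6, γ to the ketone, then expulsion of the C5–O bond; the known conversion of α-ionone 4,5-epoxides into 4-hydroxy-β-ionones) moves the double bond to C5=C6 without touching the C4–O bond, so the cis-3,4-diol keeps the configuration set in step 8.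

Step 10
Reactants: 13 (3S,4R)-3,4-dihydroxy-β-ionone
Product: 14 (1E)-1-[(3R,4S)-3,4-dihydroxy-2,6,6-trimethylcyclohex-1-en-1-yl]-3-methylpenta-1,4-dien-3-ol
Conditions: CH2=CHMgBr (4 equiv), THF, −40 → 0 °C; sat. aq. NH4Cl
Reagents that add atoms: vinylmagnesium bromide, C=C[Mg]Br
Why: Grignard 1,2-addition to the β-ionone-type ketone, as in the classical vinyl-β-ionol synthesis, proceeds after two equivalents have been used up by the diol and creates no stereocentre that survives step 12.

Step 11
Reactants: 14 (1E)-1-[(3R,4S)-3,4-dihydroxy-2,6,6-trimethylcyclohex-1-en-1-yl]-3-methylpenta-1,4-dien-3-ol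
Product: 15 (1S,2R)-4-[(1E)-3-hydroxy-3-methylpenta-1,4-dien-1-yl]-3,5,5-trimethylcyclohex-3-ene-1,2-diyl diacetate
Conditions: Ac2O (2.5 equiv), pyridine, 0 °C → rt
Reagents that add atoms: acetic anhydride, CC(=O)OC(C)=O
Why: Acylation with Ac2O/pyridine esterifies only the two secondary hydroxyls, the tertiary carbinol being inert without an acyl-transfer catalyst, and the acetates deactivate the allylic C4–O bond toward ionisation in step 12.

Step 12
Reactants: 15 diacetate carbinol
Product: 16 {(2E,4E)-5-[(3R,4S)-3,4-bis(acetyloxy)-2,6,6-trimethylcyclohex-1-en-1-yl]-3-methylpenta-2,4-dien-1-yl}triphenylphosphonium bromide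
Conditions: PPh3·HBr (1.1 equiv), CH2Cl2, 0 °C → rt
Reagents that add atoms: triphenylphosphine hydrobromide, [Br-].c1ccc(cc1)[PH+](c1ccccc1)c1ccccc1
Why: The same acid-mediated allylic transposition as in step 6 should ionise the tertiary carbinol selectively and place PPh3 at C11 with E geometry, the two acetoxy groups retarding ionisation at C4.

Step 13
Reactants: 16 β-type C15 phosphonium bromide; 11 C25 aldehyde
Product: 19 (3S,4R,3'R,6'R)-β,ε-carotene-3,4,3'-triol, via β-C15 ylide 17 (not isolated), via C40 triester 18 (not isolated)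
Conditions: 1,2-epoxybutane/EtOH, 65 °C; then NaOMe (0.5 equiv), MeOH/THF, rt; then n-heptane, reflux (Z to E isomerisation), crystallisation
Reagents that add atoms: none
Why: Wittig olefination closes the last C11=C12 bond of the polyene, base-catalysed methanolysis (transesterification) then removes the benzoate and both acetates without touching any stereocentre, and heating should equilibrate Z-isomers to the all-E compound.

**Compound list**

1 | 4-methyl-2H-pyran-2-one | CC1=CC(=O)OC=C1 | starting material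
2 | 2-methylpropene (isobutylene) | C=C(C)C | starting material
3 | (1S,4R)-5,8,8-trimethyl-2-oxabicyclo[2.2.2]oct-5-en-3-one | O=C1O[C@@H]2C=C(C)[C@H]1C(C)(C)C2 | intermediate
4 | (1S,4R)-5,8,8-trimethyl-2-oxabicyclo[2.2.2]oct-5-en-3-ol (anomer mixture) | OC1O[C@@H]2C=C(C)[C@H]1C(C)(C)C2 | intermediate
5 | (3E)-4-[(1R,4S)-4-hydroxy-2,6,6-trimethylcyclohex-2-en-1-yl]but-3-en-2-one | CC1=C[C@@H](O)CC(C)(C)[C@H]1/C=C/C(C)=O | intermediate
6 | (1E)-1-[(1R,4S)-4-hydroxy-2,6,6-trimethylcyclohex-2-en-1-yl]-3-methylpenta-1,4-dien-3-ol (C3 epimers of the pentadienol) | CC1=C[C@@H](O)CC(C)(C)[C@H]1/C=C/C(C)(O)C=C | intermediate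
7 | (1R,4R)-4-[(1E)-3-hydroxy-3-methylpenta-1,4-dien-1-yl]-3,5,5-trimethylcyclohex-2-en-1-yl benzoate | CC1=C[C@H](OC(=O)c2ccccc2)CC(C)(C)[C@H]1/C=C/C(C)(O)C=C | intermediate
8 | {(2E,4E)-5-[(1R,4R)-4-(benzoyloxy)-2,6,6-trimethylcyclohex-2-en-1-yl]-3-methylpenta-2,4-dien-1-yl}triphenylphosphonium bromide | CC1=C[C@H](OC(=O)c2ccccc2)CC(C)(C)[C@H]1/C=C/C(C)=C/C[P+](c1ccccc1)(c1ccccc1)c1ccccc1.[Br-] | intermediate
9 | (2E,4E,6E)-2,7-dimethylocta-2,4,6-trienedial | O=C/C(C)=C/C=C/C=C(C)/C=O | starting material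
10 | ε-C15 ylide, (1R,4R)-3,5,5-trimethyl-4-[(1E,3E)-3-methyl-5-(triphenyl-λ5-phosphanylidene)penta-1,3-dien-1-yl]cyclohex-2-en-1-yl benzoate | CC1=C[C@H](OC(=O)c2ccccc2)CC(C)(C)[C@H]1/C=C/C(C)=C/C=P(c1ccccc1)(c1ccccc1)c1ccccc1 | intermediate (not isolated)
11 | (2E,4E,6E,8E,10E,12E)-13-[(1R,4R)-4-(benzoyloxy)-2,6,6-trimethylcyclohex-2-en-1-yl]-2,7,11-trimethyltrideca-2,4,6,8,10,12-hexaenal | CC1=C[C@H](OC(=O)c2ccccc2)CC(C)(C)[C@H]1/C=C/C(C)=C/C=C/C(C)=C/C=C/C=C(C)/C=O | intermediate
12 | (3E)-4-[(1R,2R,5S,6S)-5-hydroxy-1,3,3-trimethyl-7-oxabicyclo[4.1.0]heptan-2-yl]but-3-en-2-one | CC(=O)/C=C/[C@@H]1C(C)(C)C[C@H](O)[C@@H]2O[C@]12C | intermediate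
13 | (3E)-4-[(3R,4S)-3,4-dihydroxy-2,6,6-trimethylcyclohex-1-en-1-yl]but-3-en-2-one | CC(=O)/C=C/C1=C(C)[C@@H](O)[C@@H](O)CC1(C)C | intermediate
14 | (1E)-1-[(3R,4S)-3,4-dihydroxy-2,6,6-trimethylcyclohex-1-en-1-yl]-3-methylpenta-1,4-dien-3-ol (C3 epimers of the pentadienol) | C=CC(C)(O)/C=C/C1=C(C)[C@@H](O)[C@@H](O)CC1(C)C | intermediate
15 | (1S,2R)-4-[(1E)-3-hydroxy-3-methylpenta-1,4-dien-1-yl]-3,5,5-trimethylcyclohex-3-ene-1,2-diyl diacetate | C=CC(C)(O)/C=C/C1=C(C)[C@@H](OC(C)=O)[C@@H](OC(C)=O)CC1(C)C | intermediate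
16 | {(2E,4E)-5-[(3R,4S)-3,4-bis(acetyloxy)-2,6,6-trimethylcyclohex-1-en-1-yl]-3-methylpenta-2,4-dien-1-yl}triphenylphosphonium bromide | [Br-].C(/C=C(C)/C=C/C1=C(C)[C@@H](OC(C)=O)[C@@H](OC(C)=O)CC1(C)C)[P+](c1ccccc1)(c1ccccc1)c1ccccc1 | intermediate
17 | β-C15 ylide, (1S,2R)-3,5,5-trimethyl-4-[(1E,3E)-3-methyl-5-(triphenyl-λ5-phosphanylidene)penta-1,3-dien-1-yl]cyclohex-3-ene-1,2-diyl diacetate | c1ccccc1P(c1ccccc1)(c1ccccc1)=C/C=C(C)/C=C/C1=C(C)[C@@H](OC(C)=O)[C@@H](OC(C)=O)CC1(C)C | intermediate (not isolated)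
18 | C40 triester, (3S,4R,3'R,6'R)-3,4-bis(acetyloxy)-β,ε-caroten-3'-yl benzoate | CC1=C[C@H](OC(=O)c2ccccc2)CC(C)(C)[C@H]1/C=C/C(C)=C/C=C/C(C)=C/C=C/C=C(C)/C=C/C=C(C)/C=C/C1=C(C)[C@@H](OC(C)=O)[C@@H](OC(C)=O)CC1(C)C | intermediate (not isolated)
19 | (3S,4R,3'R,6'R)-β,ε-carotene-3,4,3'-triol | CC1=C[C@H](O)CC(C)(C)[C@H]1/C=C/C(C)=C/C=C/C(C)=C/C=C/C=C(C)/C=C/C=C(C)/C=C/C1=C(C)[C@@H](O)[C@@H](O)CC1(C)C | target

**Step count and risks**

Total step count: 13. Longest linear sequence: 9 steps (steps 1, 2, 3, 8, 9, 10, 11, 12, 13).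

Steps most likely to fail:

Step 1. The silyloxypyrylium ion pair may be too weak an electrophile for isobutylene. Isobutylene may also be lost to cationic oligomerisation or react in an ene sense, and the chiral anion may not distinguish the faces of so small a diene. The fallback uses known chemistry and does not pass through the cycloaddition; it sets out from no compound of the route but from commercial racemic α-ionone F1, and comes back at 5. Ketalisation with ethylene glycol gives the dioxolane F2. Allylic oxidation at C3 (t-BuOOH with aq. NaOCl) gives the 3-oxo ketal F3. Reduction of the ring enone (NaBH4, CeCl3) gives the 3-hydroxy ketal F4 as racemic cis and trans isomers. The cis racemate is separated by chromatography and resolved by lipase-catalysed acetylation with vinyl acetate, the enzyme being chosen so that the (3S,6R) alcohol F5 stays unacylated while its enantiomer is removed as the acetate F6. Mild acid hydrolysis of the ketal of F5 then gives 5.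

Step 3. Olefination may be slow because the aldehyde is masked as the lactol, and the heating then needed may cause epimerisation at C6 or migration of the ring double bond into conjugation; the cis-hydroxyl may also re-close onto the new enone by oxa-Michael addition. The fallback sets out from 3 and comes back at 5. Aminolysis of the lactone with MeONHMe·HCl/AlMe3 gives the cis-hydroxy Weinreb amide F7. Silylation (TBSCl, imidazole) gives the silyl ether F8. iBu2AlH reduces this to the aldehyde F9, which has neither the ring–chain equilibrium nor the internal nucleophile. Wittig reaction with the same ylide at lower temperature gives the silyl ether F10, and Bu4NF liberates 5.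

Step 12. Ionisation of the allylic C4–O bond, with loss of acetate and formation of dehydrated or rearranged polyenes, may compete with the wanted ionisation of the tertiary carbinol. The fallback avoids carbocations altogether; it sets out from 13 and comes back at 19. Silylation (TBSOTf, 2,6-lutidine) gives the bis-silyl ether F11. Horner–Wadsworth–Emmons reaction with triethyl phosphonoacetate/NaH gives the C15 ester F12 (2E isomer separated). iBu2AlH gives the allylic alcohol F13. CBr4/PPh3 gives the bromide F14, and PPh3 converts it into the phosphonium bromide F15. Wittig reaction with 11 in 1,2-epoxybutane gives the C40 bis-silyl ether benzoate F16. Bu4NF followed by NaOMe/MeOH gives 19.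

**Further compounds**

F1 | step 1 | racemic α-ionone, (3E)-4-(2,6,6-trimethylcyclohex-2-en-1-yl)but-3-en-2-one | CC1=CCCC(C)(C)C1/C=C/C(C)=O
F2 | step 1 | racemic 2-methyl-2-[(E)-2-(2,6,6-trimethylcyclohex-2-en-1-yl)ethenyl]-1,3-dioxolane | CC1=CCCC(C)(C)C1/C=C/C2(C)OCCO2
F3 | step 1 | racemic 3,5,5-trimethyl-4-[(E)-2-(2-methyl-1,3-dioxolan-2-yl)ethenyl]cyclohex-2-en-1-one | CC1=CC(=O)CC(C)(C)C1/C=C/C2(C)OCCO2
F4 | step 1 | 3,5,5-trimethyl-4-[(E)-2-(2-methyl-1,3-dioxolan-2-yl)ethenyl]cyclohex-2-en-1-ol (racemic cis and trans isomers) | CC1=CC(O)CC(C)(C)C1/C=C/C2(C)OCCO2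
F5 | step 1 | (1S,4R)-3,5,5-trimethyl-4-[(E)-2-(2-methyl-1,3-dioxolan-2-yl)ethenyl]cyclohex-2-en-1-ol | CC1=C[C@@H](O)CC(C)(C)[C@H]1/C=C/C2(C)OCCO2
F6 | step 1 | (1R,4S)-3,5,5-trimethyl-4-[(E)-2-(2-methyl-1,3-dioxolan-2-yl)ethenyl]cyclohex-2-en-1-yl acetate | CC1=C[C@H](OC(C)=O)CC(C)(C)[C@@H]1/C=C/C2(C)OCCO2
F7 | step 3 | (1R,4S)-4-hydroxy-N-methoxy-N,2,6,6-tetramethylcyclohex-2-ene-1-carboxamide | CC1=C[C@@H](O)CC(C)(C)[C@H]1C(=O)N(C)OC
F8 | step 3 | (1R,4S)-4-[(tert-butyldimethylsilyl)oxy]-N-methoxy-N,2,6,6-tetramethylcyclohex-2-ene-1-carboxamide | CC1=C[C@@H](O[Si](C)(C)C(C)(C)C)CC(C)(C)[C@H]1C(=O)N(C)OC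
F9 | step 3 | (1R,4S)-4-[(tert-butyldimethylsilyl)oxy]-2,6,6-trimethylcyclohex-2-ene-1-carbaldehyde | CC1=C[C@@H](O[Si](C)(C)C(C)(C)C)CC(C)(C)[C@H]1C=O
F10 | step 3 | (3E)-4-[(1R,4S)-4-[(tert-butyldimethylsilyl)oxy]-2,6,6-trimethylcyclohex-2-en-1-yl]but-3-en-2-one | CC1=C[C@@H](O[Si](C)(C)C(C)(C)C)CC(C)(C)[C@H]1/C=C/C(C)=O
F11 | step 12 | (3E)-4-[(3R,4S)-3,4-bis[(tert-butyldimethylsilyl)oxy]-2,6,6-trimethylcyclohex-1-en-1-yl]but-3-en-2-one | CC(=O)/C=C/C1=C(C)[C@@H](O[Si](C)(C)C(C)(C)C)[C@@H](O[Si](C)(C)C(C)(C)C)CC1(C)C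
F12 | step 12 | ethyl (2E,4E)-5-[(3R,4S)-3,4-bis[(tert-butyldimethylsilyl)oxy]-2,6,6-trimethylcyclohex-1-en-1-yl]-3-methylpenta-2,4-dienoate | CCOC(=O)/C=C(C)/C=C/C1=C(C)[C@@H](O[Si](C)(C)C(C)(C)C)[C@@H](O[Si](C)(C)C(C)(C)C)CC1(C)C
F13 | step 12 | (2E,4E)-5-[(3R,4S)-3,4-bis[(tert-butyldimethylsilyl)oxy]-2,6,6-trimethylcyclohex-1-en-1-yl]-3-methylpenta-2,4-dien-1-ol | OC/C=C(C)/C=C/C1=C(C)[C@@H](O[Si](C)(C)C(C)(C)C)[C@@H](O[Si](C)(C)C(C)(C)C)CC1(C)C
F14 | step 12 | (3R,4S)-1-[(1E,3E)-5-bromo-3-methylpenta-1,3-dien-1-yl]-3,4-bis[(tert-butyldimethylsilyl)oxy]-2,6,6-trimethylcyclohex-1-ene | BrC/C=C(C)/C=C/C1=C(C)[C@@H](O[Si](C)(C)C(C)(C)C)[C@@H](O[Si](C)(C)C(C)(C)C)CC1(C)C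
F15 | step 12 | {(2E,4E)-5-[(3R,4S)-3,4-bis[(tert-butyldimethylsilyl)oxy]-2,6,6-trimethylcyclohex-1-en-1-yl]-3-methylpenta-2,4-dien-1-yl}triphenylphosphonium bromide | [Br-].C(/C=C(C)/C=C/C1=C(C)[C@@H](O[Si](C)(C)C(C)(C)C)[C@@H](O[Si](C)(C)C(C)(C)C)CC1(C)C)[P+](c1ccccc1)(c1ccccc1)c1ccccc1
F16 | step 12 | (3S,4R,3'R,6'R)-3,4-bis[(tert-butyldimethylsilyl)oxy]-β,ε-caroten-3'-yl benzoate | CC1=C[C@H](OC(=O)c2ccccc2)CC(C)(C)[C@H]1/C=C/C(C)=C/C=C/C(C)=C/C=C/C=C(C)/C=C/C=C(C)/C=C/C1=C(C)[C@@H](O[Si](C)(C)C(C)(C)C)[C@@H](O[Si](C)(C)C(C)(C)C)CC1(C)C
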